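**Retrosynthetic overview**
- Feature: spiro atom C6 is bonded to the sp2 carbon C7 of ring A. The C2–C3 dihalide unit of ring B is homoallylic to C6 through C1. Together these mark a cyclopropylcarbinyl opening of a C2–C6 bond followed by a 1,2-shift of C5 from C7 to C6.
- Late stage: C3–Br and C2–Cl come from the C2=C3 alkene (epoxide, chloride at C2, neutral deoxybromination at C3). C15 comes from methylenation of the C7 ketone, and C10–Br from Appel inversion.
- Key disconnection C5–C6: spiro ketone 15 comes from the cyclopropane-fused 7-silyloxydecalin carbinol 13.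
- 13 comes from MeLi addition and directed Simmons–Smith reaction on silyloxy-octalone 9. 9 comes from Birch reduction and hydroxyl-directed epoxidation of (R)-tetralol 4, made from 7-methoxy-2-tetralone.
- Ring order: ring A (present in the tetralone), provisional ring C (C2–C3–C4–C5–C7–C6, from the arene), cyclopropane C1–C2–C6, then ring B by contraction of a seven-membered ring formed in situ.

Key step: step 8

Numbering remark: chamigrene numbering is used throughout and equals spiro[5.5]undecane numbering. Ring B is C1–C6, C6 is the spiro atom, ring A is C6–C11, and C15 is the methylene carbon.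
Assumption: 1-bromo-N,N,2-trimethylpropenylamine is used as a stock reagent, made beforehand from the commercial chloro analogue by halide exchange.

**Step 1**
Reactants: 1 7-methoxy-2-tetralone; 2 iodomethane
Product: 3 7-methoxy-1,1-dimethyl-3,4-dihydronaphthalen-2(1H)-one
Conditions: KOt-Bu, MeI, THF/t-BuOH, 0 °C to rt
Reagents that add atoms: iodomethane (2), CI
Why: Enolate alkylation: C1 of the 2-tetralone is benzylic and alpha to the ketone, so both deprotonations and both methylations should take place there and build the C11 gem-dimethyl carbon next to the future C6.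

**Step 2**
Reactants: 3 7-methoxy-1,1-dimethyl-3,4-dihydronaphthalen-2(1H)-one
Product: 4 (2R)-7-methoxy-1,1-dimethyl-1,2,3,4-tetrahydronaphthalen-2-ol
Conditions: (S)-2-methyl-CBS-oxazaborolidine (10 mol %), BH3·SMe2, THF, −20 °C; MeOH quench
Reagents that add atoms: none
Why: Corey–Bakshi–Shibata reduction: the quaternary C11 is the large and the C9 methylene the small flank of the ketone, so the (S)-catalyst should give the (R)-carbinol at C10, the stereocentre from which all others are relayed.

**Step 3**
Reactants: 4 (2R)-7-methoxy-1,1-dimethyl-1,2,3,4-tetrahydronaphthalen-2-ol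
Product: 6 (7R)-7-hydroxy-8,8-dimethyl-3,4,5,6,7,8-hexahydronaphthalen-2(1H)-one, via Birch dienol methyl ether 5 (not isolated)
Conditions: Li, NH3(l)/THF/t-BuOH, −78 to −33 °C; then (CO2H)2 (cat.), THF/MeOH/H2O, rt
Reagents that add atoms: water, O
Why: Birch reduction of the anisole ring leaves the enol ether C3=C4 and the tetrasubstituted ring-fusion alkene C6=C7, and oxalic acid is mild enough to hydrolyse the enol ether to the C3 ketone without moving C6=C7 into conjugation.

**Step 4**
Reactants: 6 (7R)-7-hydroxy-8,8-dimethyl-3,4,5,6,7,8-hexahydronaphthalen-2(1H)-one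
Product: 8 (4aR,7R)-4a,7-dihydroxy-8,8-dimethyl-4,4a,5,6,7,8-hexahydronaphthalen-2(3H)-one, via syn epoxy ketone 7 (not isolated)
Conditions: VO(acac)2 (3 mol %), t-BuOOH, CH2Cl2, 0 °C to rt; then DBU (20 mol %), rt
Reagents that add atoms: tert-butyl hydroperoxide, CC(C)(C)OO
Why: Vanadium-catalysed hydroxyl-directed epoxidation of a cyclic homoallylic alcohol (3-cyclohexenol type) delivers oxygen to the face of C6=C7 that bears the C10 hydroxyl, which is the cis C7–O/C10–O relation needed later and the opposite of what steric control by a C10 ether would be expected to give, and base-induced E1cB opening of the beta,gamma-epoxy ketone at C6 then leaves the C7 carbinol and the C2=C6 enone.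

**Step 5**
Reactants: 8 (4aR,7R)-4a,7-dihydroxy-8,8-dimethyl-4,4a,5,6,7,8-hexahydronaphthalen-2(3H)-one
Product: 9 (4aR,7R)-8,8-dimethyl-4a,7-bis(triethylsilyloxy)-4,4a,5,6,7,8-hexahydronaphthalen-2(3H)-one
Conditions: Et3SiOTf, 2,6-lutidine, CH2Cl2, −78 to 0 °C
Reagents that add atoms: triethylsilyl triflate, CC[Si](CC)(CC)OS(=O)(=O)C(F)(F)F
Why: Silylation with a silyl triflate is strong enough for the tertiary C7 hydroxyl; the C10 ether is a protecting group, whereas the C7 ether keeps this second, equally ionisable carbinol from leaving in step 8 while still serving as the electron donor of the 1,2-shift.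

**Step 6**
Reactants: 9 bis(triethylsilyl) enone; 10 methyllithium
Product: 11 (2S,4aR,7R)-2,8,8-trimethyl-4a,7-bis(triethylsilyloxy)-2,3,4,4a,5,6,7,8-octahydronaphthalen-2-ol (C3–OH cis to C7–OSiEt3)
Conditions: MeLi, Et2O/THF, −78 °C; then H2O; Et3N-washed silica
Reagents that add atoms: methyllithium (10), [Li]C
Why: 1,2-Addition of an organolithium to an enone: axial attack on the half-chair from the face opposite to the pseudoaxial C7 silyloxy group should place the C3 hydroxyl cis to it, a configuration that only serves to steer step 7 because C3 becomes sp2 in step 8.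

**Step 7**
Reactants: 11 tertiary allylic alcohol; 12 diiodomethane
Product: 13 2,8,8-trimethyl-4a,7-bis(triethylsilyloxy)decahydrocyclopropa[d]naphthalen-2-ol (chamigrene numbering 2R,3S,6S,7R,10R; C1, C3–OH and C7–OSiEt3 on one face, C10–OSiEt3 cis to C7–O)
Conditions: Et2Zn, CH2I2, CH2Cl2, −20 °C to rt; sat. aq. NaHCO3
Reagents that add atoms: diiodomethane (12), ICI
Why: Hydroxyl-directed Simmons–Smith cyclopropanation (Furukawa variant): the zinc alkoxide of the C3 carbinol delivers CH2 (C1) to its own face of C2=C6, a direction known to override the hindrance by an angular group and an 8,8-dimethyl unit in octalin-2-ols, so C1, C3–O and C7–O end up cis.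

**Step 8**
Reactants: 13 cyclopropane-fused decalin carbinol
Product: 15 (6R,10R)-3,11,11-trimethyl-10-(triethylsilyloxy)spiro[5.5]undec-2-en-7-one, via ring-expanded C6 cation 14 (not isolated)
Conditions: Tf2NH (5 mol %), CH2Cl2, −78 to −20 °C; Et3N quench
Reagents that add atoms: none
Why: Proposed new method: the acid ionises the only free carbinol (C3) to a tertiary cyclopropylcarbinyl cation, the C2–C6 bond opens to the C2=C3 alkene and the tertiary cation 14 at C6 inside a seven-membered ring (C6–C1–C2–C3–C4–C5–C7), and C5 then shifts from C7 to C6 under the push of the C7 silyloxy oxygen, after which transfer of Et3Si to the liberated water gives the C7 ketone irreversibly and returns the acid. The closest known reactions are the acid-catalysed thujopsene-to-chamigrene rearrangement, which uses the same C2–C6 opening and the same C5 shift but ends in unselective proton loss, and the semipinacol rearrangement of alpha-silyloxy carbocations; coupling the two in one cascade is the new element. Ring B (C1–C6) is closed by ring contraction, a 1,2-alkyl shift that forms C5–C6 and turns the seven-membered ring into a six-membered one, not by an end-to-end cyclisation. The new stereocentre C6 is controlled by C7: C5 stays on the face of ring A that it occupies at C7 (anti to the C7 oxygen) and enters the lobe vacated by C2, so 7R is translated into 6R while C2, C3 and C7 cease to be stereocentres. Two selectivities are needed: ionisation at C3 rather than at C7, itself a tertiary cyclopropylcarbinyl position, is secured by leaving only C3 as a free hydroxyl, by the poorer leaving ability of the silyl ether and by the fully substituted C6 that takes up the charge of the C3 cation; migration of C5 rather than C8 is secured because ring A holds the C7–C8 bond close to the nodal plane of the C6 cation and its shift would shrink ring A to a cyclopentane, whereas the C7–C5 bond of the flexible seven-membered ring can align with the empty orbital. Dienes formed by proton loss can re-enter through reprotonation, so the ketone should act as the sink.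

**Step 9**
Reactants: 15 silyloxy spiro ketone
Product: 16 (6R,10R)-10-hydroxy-3,11,11-trimethylspiro[5.5]undec-2-en-7-one
Conditions: HF·pyridine, THF, 0 °C to rt
Reagents that add atoms: none
Why: Fluoride cleavage of a silyl ether; the ketone and the trisubstituted alkene are inert and no stereocentre is touched.

**Step 10**
Reactants: 16 hydroxy spiro ketone
Product: 17 (6R,10S)-10-bromo-3,11,11-trimethylspiro[5.5]undec-2-en-7-one
Conditions: CBr4, PPh3, toluene, 80 °C
Reagents that add atoms: tetrabromomethane, BrC(Br)(Br)Br
Why: Appel reaction: the oxyphosphonium salt is displaced by bromide in an SN2 step with inversion (10R to 10S), which is slow at this neopentyl position but known for 2,2-dimethylcyclohexanols, and it is placed here because no other halide, no exocyclic alkene and no acid-labile group is yet present.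

**Step 11**
Reactants: 17 bromo spiro ketone; 18 Cp2TiMe2
Product: 19 (6S,10S)-10-bromo-3,11,11-trimethyl-7-methylidenespiro[5.5]undec-2-ene (10-bromo-beta-chamigrene)
Conditions: Cp2TiMe2, toluene, 80 °C, dark
Reagents that add atoms: Cp2TiMe2 (18), [CH3-].[CH3-].[Ti+4].c1cc[cH-]c1.c1cc[cH-]c1
Why: Petasis methylenation: Cp2Ti=CH2 formed on heating is small and non-basic, so it should convert the hindered, enolisable C7 ketone into the C7=C15 methylene without touching the equatorial neopentyl bromide.

**Step 12**
Reactants: 19 10-bromo-beta-chamigrene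
Product: 20 (2S,3R,6S,10S)-2,3-epoxide of 19 (oxirane oxygen on the face of ring B anti to C7, syn to C11)
Conditions: mCPBA, CH2Cl2, −20 to 0 °C
Reagents that add atoms: mCPBA, OOC(=O)c1cccc(Cl)c1
Why: Prilezhaev epoxidation: the trisubstituted C2=C3 alkene is more electron-rich and less hindered than the C7=C15 methylene next to C6, and with C11 equatorial and C7 axial on ring B the peracid should approach the face anti to C7, which sets C3 (3R) and places the oxygen trans to the future chloride.

**Step 13**
Reactants: 20 epoxide
Product: 21 (2R,3R,6S,10S)-10-bromo-2-chloro-3,11,11-trimethyl-7-methylidenespiro[5.5]undecan-3-ol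
Conditions: LiCl, AcOH, THF, rt to 45 °C
Reagents that add atoms: lithium chloride, [Li+].[Cl-]
Why: SN2 opening of an epoxide by chloride under weakly acidic conditions: attack at the secondary C2 with inversion is favoured both by the lower substitution and by the Fürst–Plattner rule in the half-chair with C7 axial, and the equatorial C10 bromide holds ring A so that C15 leans away from C2, giving the trans-diaxial chlorohydrin with 2R.

**Step 14**
Reactants: 21 chlorohydrin
Product: 22 (2R,3R,6S,10S)-3,10-dibromo-2-chloro-3,11,11-trimethyl-7-methylidenespiro[5.5]undecane (target)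
Conditions: Me2C=C(Br)NMe2, CH2Cl2, 0 °C to rt
Reagents that add atoms: 1-bromo-N,N,2-trimethylpropenylamine, CC(C)=C(Br)N(C)C
Why: Deoxybromination of a tertiary alcohol with an alpha-bromoenamine under neutral conditions: the O-alkyl imidate salt ionises with help from the antiperiplanar C2 chlorine and bromide returns to C3 anti to that chlorine, so the C–O bond should be replaced with retention (3R), while the absence of free HBr spares the C7=C15 alkene.

**Compound list**
1 | 7-methoxy-2-tetralone | COc1ccc2c(c1)CC(=O)CC2 | starting material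
2 | iodomethane | CI | starting material
3 | 7-methoxy-1,1-dimethyl-3,4-dihydronaphthalen-2(1H)-one | COc1ccc2c(c1)C(C)(C)C(=O)CC2 | intermediate
4 | (2R)-7-methoxy-1,1-dimethyl-1,2,3,4-tetrahydronaphthalen-2-ol | COc1ccc2c(c1)C(C)(C)[C@H](O)CC2 | intermediate
5 | (2R)-7-methoxy-1,1-dimethyl-1,2,3,4,5,8-hexahydronaphthalen-2-ol (not isolated) | COC1=CCC2=C(C1)C(C)(C)[C@H](O)CC2 | intermediate
6 | (7R)-7-hydroxy-8,8-dimethyl-3,4,5,6,7,8-hexahydronaphthalen-2(1H)-one | O=C1CCC2=C(C1)C(C)(C)[C@H](O)CC2 | intermediate
7 | C6–C7 epoxide of 6, oxygen cis to the C10 hydroxyl (not isolated) | O=C1CC[C@@]23O[C@]2(C1)C(C)(C)[C@H](O)CC3 | intermediate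
8 | (4aR,7R)-4a,7-dihydroxy-8,8-dimethyl-4,4a,5,6,7,8-hexahydronaphthalen-2(3H)-one | O=C1CC[C@]2(O)CC[C@@H](O)C(C)(C)C2=C1 | intermediate
9 | bis(triethylsilyl) ether of 8 | O=C1CC[C@]2(O[Si](CC)(CC)CC)CC[C@@H](O[Si](CC)(CC)CC)C(C)(C)C2=C1 | intermediate
10 | methyllithium | [Li]C | starting material
11 | (2S,4aR,7R)-2,8,8-trimethyl-4a,7-bis(triethylsilyloxy)-2,3,4,4a,5,6,7,8-octahydronaphthalen-2-ol | C[C@]1(O)CC[C@]2(O[Si](CC)(CC)CC)CC[C@@H](O[Si](CC)(CC)CC)C(C)(C)C2=C1 | intermediate
12 | diiodomethane | ICI | starting material
13 | cyclopropane-fused decalin carbinol, C7 and C10 triethylsilyl ethers (key-step precursor) | CC[Si](CC)(CC)O[C@@]12CC[C@@H](O[Si](CC)(CC)CC)C(C)(C)[C@]1(C3)[C@@H]3[C@@](C)(O)CC2 | intermediate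
14 | ring-expanded homoallylic C6 cation (not isolated) | CC[Si](CC)(CC)O[C@@]12CC[C@@H](O[Si](CC)(CC)CC)C(C)(C)[C+]1CC=C(C)CC2 | intermediate
15 | (6R,10R)-3,11,11-trimethyl-10-(triethylsilyloxy)spiro[5.5]undec-2-en-7-one (key-step product) | O=C1CC[C@@H](O[Si](CC)(CC)CC)C(C)(C)[C@]12CCC(C)=CC2 | intermediate
16 | (6R,10R)-10-hydroxy-3,11,11-trimethylspiro[5.5]undec-2-en-7-one | O=C1CC[C@@H](O)C(C)(C)[C@]12CCC(C)=CC2 | intermediate
17 | (6R,10S)-10-bromo-3,11,11-trimethylspiro[5.5]undec-2-en-7-one | O=C1CC[C@H](Br)C(C)(C)[C@]12CCC(C)=CC2 | intermediate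
18 | Cp2TiMe2 | [CH3-].[CH3-].[Ti+4].c1cc[cH-]c1.c1cc[cH-]c1 | starting material
19 | (6S,10S)-10-bromo-beta-chamigrene | C=C1CC[C@H](Br)C(C)(C)[C@]12CCC(C)=CC2 | intermediate
20 | (2S,3R,6S,10S)-10-bromo-2,3-epoxy-beta-chamigrane with C7=C15 | C=C1CC[C@H](Br)C(C)(C)[C@]12CC[C@@]3(C)O[C@H]3C2 | intermediate
21 | (2R,3R,6S,10S)-10-bromo-2-chloro-3,11,11-trimethyl-7-methylidenespiro[5.5]undecan-3-ol | C=C1CC[C@H](Br)C(C)(C)[C@]12CC[C@@](C)(O)[C@H](Cl)C2 | intermediate
22 | (2R,3R,6S,10S)-3,10-dibromo-2-chloro-3,11,11-trimethyl-7-methylidenespiro[5.5]undecane | C=C1CC[C@H](Br)C(C)(C)[C@]12CC[C@@](C)(Br)[C@H](Cl)C2 | target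

**Step count**
Total steps: 14. Longest linear sequence: 14 (from 1).

**Steps most likely to fail**

Step 8 (labelled step).
- What may go wrong: the C6 cation may be diverted by a shift of C8 that contracts ring A, or by a methyl shift from C11. Proton loss may occur without re-entry into the cascade. The C7 silyl group may be lost early, followed by ionisation at C7.
- Fallback (known chemistry, the two events separated): it sets out from 13. Solvolysis with PPTS in aqueous acetone at rt is the known cyclopropylcarbinyl-to-homoallyl hydration of the thujopsene-to-widdrol type. Water should enter at C6 anti to the departing C2 and give the ring-expanded homoallylic tertiary alcohol F1.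
- In F1 the C7–C5 bond can stand antiperiplanar to the C6–OH bond. A separate classical semipinacol rearrangement (BF3·OEt2, CH2Cl2, −78 °C) should therefore move C5 with inversion at C6 and come back to the route at 15.

Step 14.
- What may go wrong: the ionised C3 centre may lose a proton from C4 or from the C3 methyl. Bromide may attack C2 of the bridged ion, which moves chlorine to C3. The C7=C15 alkene may capture the cation.
- Fallback (ring B halogenated before the methylene exists, so acidic reagents become usable): it sets out from 17. mCPBA should give the epoxy ketone F2, and LiCl/AcOH the chlorohydrin ketone F3. Me3SiBr in CH2Cl2 at 0 °C to rt should then give the bromochloro ketone F4 through the same chlorine-assisted retention.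
- The C7 ketone is methylenated last with Cp2Ti(CH2)(Cl)AlMe2 in THF/pyridine at −40 to 0 °C. This comes back to the route at 22.

Step 10.
- What may go wrong: the slow displacement next to C11 and close to the quaternary C6 may let elimination towards C9, or a methyl shift from C11, take over.
- Fallback (bromide installed before the spiro centre exists): it sets out from 8, where C6 is still sp2 and no axial carbon substituent lies on the backside trajectory. CBr4/PPh3 should convert only the secondary C10 hydroxyl, with inversion, into the bromo hydroxy enone F5.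
- Et3SiOTf/2,6-lutidine should give the C7 silyl ether F6, MeLi the tertiary allylic alcohol F7, and Et2Zn/CH2I2 the bromo cyclopropyl carbinol F8.
- Treatment of F8 with Tf2NH as in step 8 should come back to the route directly at 17. Steps 9 and 10 are then omitted, and the bromide is equatorial in the conformer in which C5 is aligned for migration.

**Further compounds**
F1 | step 8 | bicyclo[5.4.0]undecene with C2=C3, C6–OH cis to C7–OSiEt3, C10–OSiEt3 | CC[Si](CC)(CC)O[C@@]12CC[C@@H](O[Si](CC)(CC)CC)C(C)(C)[C@]1(O)CC=C(C)CC2
F2 | step 14 | (2S,3R,6R,10S)-10-bromo-2,3-epoxy-3,11,11-trimethylspiro[5.5]undecan-7-one | O=C1CC[C@H](Br)C(C)(C)[C@]12CC[C@@]3(C)O[C@H]3C2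
F3 | step 14 | 10-bromo-2-chloro-3-hydroxy-3,11,11-trimethylspiro[5.5]undecan-7-one (Cl and OH trans) | O=C1CC[C@H](Br)C(C)(C)[C@]12CC[C@@](C)(O)[C@H](Cl)C2
F4 | step 14 | 3,10-dibromo-2-chloro-3,11,11-trimethylspiro[5.5]undecan-7-one (Cl and C3–Br trans) | O=C1CC[C@H](Br)C(C)(C)[C@]12CC[C@@](C)(Br)[C@H](Cl)C2
F5 | step 10 | (4aS,7S)-7-bromo-4a-hydroxy-8,8-dimethyl-4,4a,5,6,7,8-hexahydronaphthalen-2(3H)-one | O=C1CC[C@]2(O)CC[C@H](Br)C(C)(C)C2=C1
F6 | step 10 | triethylsilyl ether of F5 | O=C1CC[C@]2(O[Si](CC)(CC)CC)CC[C@H](Br)C(C)(C)C2=C1
F7 | step 10 | 7-bromo-2,8,8-trimethyl-4a-(triethylsilyloxy)-2,3,4,4a,5,6,7,8-octahydronaphthalen-2-ol (C3–OH cis to C7–O) | C[C@]1(O)CC[C@]2(O[Si](CC)(CC)CC)CC[C@H](Br)C(C)(C)C2=C1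
F8 | step 10 | C10-bromo analogue of 13 | CC[Si](CC)(CC)O[C@@]12CC[C@H](Br)C(C)(C)[C@]1(C3)[C@@H]3[C@@](C)(O)CC2
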